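**Retrosynthetic overview**
- The target comes from one final methanolysis of a tris-ester (two aryl pivalates, one allylic acetate) of the complete bicyclo[3.3.1]nonane.
- Ring B (C1–C8–C7–C6–C5–C9) is closed last, by a formic acid cation–enol cyclisation (C5–C6 bond) of a dearomatised, fully substituted acylphloroglucinol; the lavandulyl stereocentre becomes C7 and directs the ring closure.
- That dienone comes from C-prenylation after removal of a methyl ester, which serves as a traceless blocking group so that the two non-acyl ring carbons are never ambiguous.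
- Key step: palladium-catalysed dearomative allylation of a hexasubstituted benzoate with the complete, enantiopure hydroxygeranyl chain (as its diacetate), creating the C1 quaternary centre; ring A is the former benzene ring.
- The arene is assembled from methyl 2,4,6-trihydroxybenzoate, protocatechuic acid and (S)-lavandulyl triflate (Evans alkylation); the chain comes from (E)-4-acetoxy-2-methylbut-2-enal (Keck allylation, cross-metathesis).

Assumption: all β-triketone compounds are drawn and named as single enol tautomers (descriptors refer to the tautomer drawn), and in step 12 the matched ligand enantiomer is used (the sense of induction is to be established on the first run).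

**Step 1**
Reactants: 1 3,4-dihydroxybenzoic acid
Product: 2 3,4-bis(pivaloyloxy)benzoic acid
Conditions: pivaloyl chloride (2.3 equiv), aq. NaOH, THF, 0 °C; then HCl to pH 2
Reagents that add atoms: pivaloyl chloride, CC(C)(C)C(Cl)=O
Why: Schotten–Baumann O-acylation of the two phenoxides gives hindered aryl pivalates that survive the later amide bases, palladium and formic acid and are removed in the final methanolysis.

**Step 2**
Reactants: 2 3,4-bis(pivaloyloxy)benzoic acid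
Product: 3 3,4-bis(pivaloyloxy)benzoyl chloride
Conditions: (COCl)2, DMF (cat.), CH2Cl2, 0 °C to rt
Reagents that add atoms: oxalyl chloride, O=C(Cl)C(Cl)=O
Why: Vilsmeier-catalysed acid chloride formation under neutral conditions leaves the aryl pivalates intact.

**Step 3**
Reactants: 3 3,4-bis(pivaloyloxy)benzoyl chloride; 4 methyl 2,4,6-trihydroxybenzoate
Product: 5 methyl 3-[3,4-bis(pivaloyloxy)benzoyl]-2,4,6-trihydroxybenzoate
Conditions: AlCl3 (4 equiv), PhNO2–CH2Cl2, 0 to 40 °C; cold aq. HCl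
Reagents that add atoms: none
Why: Friedel–Crafts C-acylation (O-acylation/Fries manifold) at one of the two equivalent free ring carbons, after which ester and ketone deactivate the ring so exactly one free ring carbon remains.

**Step 4**
Reactants: 6 (S)-4-benzyloxazolidin-2-one; 7 3-methylbut-2-enoyl chloride
Product: 8 (S)-4-benzyl-3-(3-methylbut-2-enoyl)oxazolidin-2-one
Conditions: n-BuLi, THF, −78 °C; then 7, −78 to 0 °C
Reagents that add atoms: none
Why: N-acylation of the lithiated oxazolidinone gives the Evans imide.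

**Step 5**
Reactants: 8 (S)-4-benzyl-3-(3-methylbut-2-enoyl)oxazolidin-2-one; 9 1-bromo-3-methylbut-2-ene (prenyl bromide)
Product: 10 (S)-4-benzyl-3-[(2S)-5-methyl-2-(prop-1-en-2-yl)hex-4-enoyl]oxazolidin-2-one
Conditions: NaN(SiMe3)2, THF, −78 °C; then 9, −78 to −40 °C
Reagents that add atoms: none
Why: Evans deconjugative alkylation, in which γ-deprotonation gives the chelated Z(O)-dienolate and prenyl bromide attacks the α-carbon on the face opposite the benzyl group, setting the (2S) centre that becomes C7.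

**Step 6**
Reactants: 10 (S)-4-benzyl-3-[(2S)-5-methyl-2-(prop-1-en-2-yl)hex-4-enoyl]oxazolidin-2-one
Product: 11 (S)-lavandulol [(2S)-5-methyl-2-(prop-1-en-2-yl)hex-4-en-1-ol]
Conditions: LiBH4, MeOH (1 equiv), Et2O, 0 °C
Reagents that add atoms: none
Why: reductive removal of the auxiliary by borohydride leaves the α-stereocentre and both alkenes untouched.

**Step 7**
Reactants: 11 (S)-lavandulol
Product: 12 (S)-lavandulyl triflate [(2S)-5-methyl-2-(prop-1-en-2-yl)hex-4-en-1-yl trifluoromethanesulfonate]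
Conditions: Tf2O, 2,6-lutidine, CH2Cl2, −78 °C; cold pentane filtration, used at once
Reagents that add atoms: triflic anhydride, O=S(=O)(OS(=O)(=O)C(F)(F)F)C(F)(F)F
Why: O-sulfonylation at low temperature gives the leaving group needed for SN2 C-alkylation with this β-branched homoallylic carbon.

**Step 8**
Reactants: 5 methyl 3-[3,4-bis(pivaloyloxy)benzoyl]-2,4,6-trihydroxybenzoate; 12 (S)-lavandulyl triflate
Product: 13 methyl 3-[3,4-bis(pivaloyloxy)benzoyl]-2,4,6-trihydroxy-5-[(2R)-5-methyl-2-(prop-1-en-2-yl)hex-4-en-1-yl]benzoate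
Conditions: LiN(SiMe3)2 (3.1 equiv), THF, −78 °C; then 12 (1.3 equiv), −78 to 0 °C; aq. NH4Cl
Reagents that add atoms: none
Why: the lithium-chelated trianion undergoes SN2 C-alkylation at its only unsubstituted ring carbon, and the lavandulyl centre is not touched (S to R is a change of CIP priorities only).

**Step 9**
Reactants: 14 (E)-4-acetoxy-2-methylbut-2-enal
Product: 15 (2E,4S)-4-hydroxy-3-methylhepta-2,6-dien-1-yl acetate
Conditions: (S)-1,1'-bi-2-naphthol (10 mol%), Ti(OiPr)4 (10 mol%), 4 Å sieves, CH2=CHCH2SnBu3 (1.5 equiv), CH2Cl2, −20 °C; aq. NaHCO3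
Reagents that add atoms: allyltributylstannane, C=CC[Sn](CCCC)(CCCC)CCCC
Why: Keck catalytic asymmetric allylation, in which the (S)-binaphthol–titanium Lewis acid exposes one aldehyde face and gives the (4S) carbinol.

**Step 10**
Reactants: 15 (2E,4S)-4-hydroxy-3-methylhepta-2,6-dien-1-yl acetate
Product: 16 (2E,4S)-4-hydroxy-3,7-dimethylocta-2,6-dien-1-yl acetate
Conditions: 2-methylbut-2-ene (excess), second-generation Grubbs catalyst RuCl2(=CHPh)(PCy3)(H2IMes) (3 mol%), CH2Cl2, 35 °C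
Reagents that add atoms: 2-methylbut-2-ene, CC=C(C)C
Why: olefin cross-metathesis converts only the terminal vinyl group into the isopropylidene terminus, while the trisubstituted alkene and the carbinol centre are inert.

**Step 11**
Reactants: 16 (2E,4S)-4-hydroxy-3,7-dimethylocta-2,6-dien-1-yl acetate
Product: 17 (2E,4S)-3,7-dimethylocta-2,6-diene-1,4-diyl diacetate
Conditions: Ac2O, pyridine, DMAP (cat.), CH2Cl2, 0 °C to rt
Reagents that add atoms: acetic anhydride, CC(=O)OC(C)=O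
Why: acetylation masks the hydroxyl so that it cannot close a tetrahydrofuran onto the neighbouring prenyl cation in the acid step.

**Step 12**
Reactants: 13 methyl 3-[3,4-bis(pivaloyloxy)benzoyl]-2,4,6-trihydroxy-5-[(2R)-5-methyl-2-(prop-1-en-2-yl)hex-4-en-1-yl]benzoate; 17 (2E,4S)-3,7-dimethylocta-2,6-diene-1,4-diyl diacetate
Product: 18 methyl (3R)-5-[3,4-bis(pivaloyloxy)benzoyl]-3-[(2E,4S)-4-acetoxy-3,7-dimethylocta-2,6-dien-1-yl]-2,6-dihydroxy-3-[(2R)-5-methyl-2-(prop-1-en-2-yl)hex-4-en-1-yl]-4-oxocyclohexa-1,5-diene-1-carboxylate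
Conditions: Pd2(dba)3·CHCl3 (2.5 mol%), DACH-phenyl Trost ligand (7.5 mol%, enantiomer giving (3R)-18), Et3N (1.2 equiv), CH2Cl2, 0 °C to rt
Reagents that add atoms: none
Why: Proposed new method: the triethylammonium salt of 13 (a vinylogous acid, soft nucleophile) attacks the unhindered CH2 terminus of the syn-π-allylpalladium complex formed by ionising the primary acetate of 17 (the hindered secondary acetate is not ionised), and because O-allylation and allylation at an acyl-bearing carbon are reversible under zerovalent palladium the allyl group ends on the only alkyl-bearing ring carbon with the E alkene retained, while the chiral pocket of the ligand selects the face of the flat nucleophile and so sets the new quaternary centre (3R, the future C1); the closest known reaction types are the Tsuji–Trost dearomative allylation of acylphloroglucinols and the palladium/Trost-ligand asymmetric allylic dearomatisation of naphthols, and any epimer at the new centre is removed after step 15.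

**Step 13**
Reactants: 18 methyl (3R)-5-[3,4-bis(pivaloyloxy)benzoyl]-3-[(2E,4S)-4-acetoxy-3,7-dimethylocta-2,6-dien-1-yl]-2,6-dihydroxy-3-[(2R)-5-methyl-2-(prop-1-en-2-yl)hex-4-en-1-yl]-4-oxocyclohexa-1,5-diene-1-carboxylate
Product: 20 (6R)-2-[3,4-bis(pivaloyloxy)benzoyl]-6-[(2E,4S)-4-acetoxy-3,7-dimethylocta-2,6-dien-1-yl]-3,5-dihydroxy-6-[(2R)-5-methyl-2-(prop-1-en-2-yl)hex-4-en-1-yl]cyclohexa-2,4-dien-1-one, via carboxylic acid 19 (not isolated)
Conditions: LiI (5 equiv), EtOAc, reflux under an argon stream; then aq. HCl (pH 3), rt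
Reagents that add atoms: none
Why: Krapcho-type dealkoxycarbonylation, in which iodide removes the methyl group of the chelated ester by SN2 and the vinylogous β-keto acid loses CO2, so the non-hydrolytic conditions spare the acetate and aryl pivalates and the quaternary centre is untouched.

**Step 14**
Reactants: 20 (6R)-2-[3,4-bis(pivaloyloxy)benzoyl]-6-[(2E,4S)-4-acetoxy-3,7-dimethylocta-2,6-dien-1-yl]-3,5-dihydroxy-6-[(2R)-5-methyl-2-(prop-1-en-2-yl)hex-4-en-1-yl]cyclohexa-2,4-dien-1-one; 9 1-bromo-3-methylbut-2-ene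
Product: 21 (6R)-2-[3,4-bis(pivaloyloxy)benzoyl]-6-[(2E,4S)-4-acetoxy-3,7-dimethylocta-2,6-dien-1-yl]-3,5-dihydroxy-4-(3-methylbut-2-en-1-yl)-6-[(2R)-5-methyl-2-(prop-1-en-2-yl)hex-4-en-1-yl]cyclohexa-2,4-dien-1-one
Conditions: LiN(SiMe3)2 (2.1 equiv), THF, −78 °C; then 9 (1.1 equiv), −78 to 0 °C; aq. NH4Cl
Reagents that add atoms: none
Why: SN2 C-alkylation of the lithium-chelated dienolate at its only C–H ring carbon (the reaction that completes the hop β-acids) places the prenyl group regiospecifically and creates no stereocentre.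

**Step 15**
Reactants: 21 (6R)-2-[3,4-bis(pivaloyloxy)benzoyl]-6-[(2E,4S)-4-acetoxy-3,7-dimethylocta-2,6-dien-1-yl]-3,5-dihydroxy-4-(3-methylbut-2-en-1-yl)-6-[(2R)-5-methyl-2-(prop-1-en-2-yl)hex-4-en-1-yl]cyclohexa-2,4-dien-1-one
Product: 22 (1S,5S,7R)-3-[3,4-bis(pivaloyloxy)benzoyl]-1-[(2E,4S)-4-acetoxy-3,7-dimethylocta-2,6-dien-1-yl]-2-hydroxy-6,6-dimethyl-5,7-bis(3-methylbut-2-en-1-yl)bicyclo[3.3.1]non-2-ene-4,9-dione
Conditions: HCO2H (98%), 0.02 M, rt, 12 h; evaporate; brief MeOH/NaHCO3 wash; chromatography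
Reagents that add atoms: none
Why: biomimetic cation–enol cyclisation, in which Markovnikov protonation of the isopropenyl group gives the tertiary cation that the prenylated enol carbon captures through a chair transition state with the C7 prenyl equatorial, so C7 (R) is the lavandulyl centre and C5 (S) is forced by the bridge from C1, while O-capture and formate capture are reversible in formic acid and material from any C1 epimer ends in a separable diastereomer.

**Step 16**
Reactants: 22 (1S,5S,7R)-3-[3,4-bis(pivaloyloxy)benzoyl]-1-[(2E,4S)-4-acetoxy-3,7-dimethylocta-2,6-dien-1-yl]-2-hydroxy-6,6-dimethyl-5,7-bis(3-methylbut-2-en-1-yl)bicyclo[3.3.1]non-2-ene-4,9-dione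
Product: 23 (1S,5S,7R)-3-(3,4-dihydroxybenzoyl)-2-hydroxy-1-[(2E,4S)-4-hydroxy-3,7-dimethylocta-2,6-dien-1-yl]-6,6-dimethyl-5,7-bis(3-methylbut-2-en-1-yl)bicyclo[3.3.1]non-2-ene-4,9-dione (CNP0142498.1)
Conditions: K2CO3 (4 equiv), degassed MeOH, argon, rt to 40 °C; aq. HCl to pH 3
Reagents that add atoms: none
Why: carbonate-mediated transesterification removes the allylic acetate and both aryl pivalates in one operation, with no stereocentre touched and the enolised trione stable as its anion.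

**Compound list**
1 | 3,4-dihydroxybenzoic acid | O=C(O)c1ccc(O)c(O)c1 | starting material
2 | 3,4-bis(pivaloyloxy)benzoic acid | CC(C)(C)C(=O)Oc1ccc(cc1OC(=O)C(C)(C)C)C(=O)O | intermediate
3 | 3,4-bis(pivaloyloxy)benzoyl chloride | CC(C)(C)C(=O)Oc1ccc(cc1OC(=O)C(C)(C)C)C(Cl)=O | intermediate
4 | methyl 2,4,6-trihydroxybenzoate | COC(=O)c1c(O)cc(O)cc1O | starting material
5 | methyl 3-[3,4-bis(pivaloyloxy)benzoyl]-2,4,6-trihydroxybenzoate | COC(=O)c1c(O)cc(O)c(C(=O)c2ccc(OC(=O)C(C)(C)C)c(OC(=O)C(C)(C)C)c2)c1O | intermediate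
6 | (S)-4-benzyloxazolidin-2-one | O=C1N[C@@H](Cc2ccccc2)CO1 | starting material
7 | 3-methylbut-2-enoyl chloride | CC(C)=CC(Cl)=O | starting material
8 | (S)-4-benzyl-3-(3-methylbut-2-enoyl)oxazolidin-2-one | CC(C)=CC(=O)N1[C@@H](Cc2ccccc2)COC1=O | intermediate
9 | 1-bromo-3-methylbut-2-ene (prenyl bromide) | CC(C)=CCBr | starting material
10 | (S)-4-benzyl-3-[(2S)-5-methyl-2-(prop-1-en-2-yl)hex-4-enoyl]oxazolidin-2-one | CC(C)=CC[C@@H](C(C)=C)C(=O)N1[C@@H](Cc2ccccc2)COC1=O | intermediate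
11 | (S)-lavandulol, (2S)-5-methyl-2-(prop-1-en-2-yl)hex-4-en-1-ol | CC(C)=CC[C@@H](C(C)=C)CO | intermediate
12 | (S)-lavandulyl triflate, (2S)-5-methyl-2-(prop-1-en-2-yl)hex-4-en-1-yl trifluoromethanesulfonate | CC(C)=CC[C@@H](C(C)=C)COS(=O)(=O)C(F)(F)F | intermediate
13 | methyl 3-[3,4-bis(pivaloyloxy)benzoyl]-2,4,6-trihydroxy-5-[(2R)-5-methyl-2-(prop-1-en-2-yl)hex-4-en-1-yl]benzoate | CC(C)=CC[C@@H](C(C)=C)Cc1c(O)c(C(=O)OC)c(O)c(C(=O)c2ccc(OC(=O)C(C)(C)C)c(OC(=O)C(C)(C)C)c2)c1O | intermediate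
14 | (E)-4-acetoxy-2-methylbut-2-enal | CC(=O)OC/C=C(\C)C=O | starting material
15 | (2E,4S)-4-hydroxy-3-methylhepta-2,6-dien-1-yl acetate | CC(=O)OC/C=C(\C)[C@@H](O)CC=C | intermediate
16 | (2E,4S)-4-hydroxy-3,7-dimethylocta-2,6-dien-1-yl acetate | CC(=O)OC/C=C(\C)[C@@H](O)CC=C(C)C | intermediate
17 | (2E,4S)-3,7-dimethylocta-2,6-diene-1,4-diyl diacetate | CC(=O)OC/C=C(\C)[C@@H](OC(C)=O)CC=C(C)C | intermediate
18 | methyl (3R)-5-[3,4-bis(pivaloyloxy)benzoyl]-3-[(2E,4S)-4-acetoxy-3,7-dimethylocta-2,6-dien-1-yl]-2,6-dihydroxy-3-[(2R)-5-methyl-2-(prop-1-en-2-yl)hex-4-en-1-yl]-4-oxocyclohexa-1,5-diene-1-carboxylate | CC(C)=CC[C@@H](C(C)=C)C[C@]1(C/C=C(\C)[C@@H](OC(C)=O)CC=C(C)C)C(O)=C(C(=O)OC)C(O)=C(C(=O)c2ccc(OC(=O)C(C)(C)C)c(OC(=O)C(C)(C)C)c2)C1=O | intermediate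
19 | (3R)-5-[3,4-bis(pivaloyloxy)benzoyl]-3-[(2E,4S)-4-acetoxy-3,7-dimethylocta-2,6-dien-1-yl]-2,6-dihydroxy-3-[(2R)-5-methyl-2-(prop-1-en-2-yl)hex-4-en-1-yl]-4-oxocyclohexa-1,5-diene-1-carboxylic acid | CC(C)=CC[C@@H](C(C)=C)C[C@]1(C/C=C(\C)[C@@H](OC(C)=O)CC=C(C)C)C(O)=C(C(=O)O)C(O)=C(C(=O)c2ccc(OC(=O)C(C)(C)C)c(OC(=O)C(C)(C)C)c2)C1=O | intermediate
20 | (6R)-2-[3,4-bis(pivaloyloxy)benzoyl]-6-[(2E,4S)-4-acetoxy-3,7-dimethylocta-2,6-dien-1-yl]-3,5-dihydroxy-6-[(2R)-5-methyl-2-(prop-1-en-2-yl)hex-4-en-1-yl]cyclohexa-2,4-dien-1-one | CC(C)=CC[C@@H](C(C)=C)C[C@]1(C/C=C(\C)[C@@H](OC(C)=O)CC=C(C)C)C(O)=CC(O)=C(C(=O)c2ccc(OC(=O)C(C)(C)C)c(OC(=O)C(C)(C)C)c2)C1=O | intermediate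
21 | (6R)-2-[3,4-bis(pivaloyloxy)benzoyl]-6-[(2E,4S)-4-acetoxy-3,7-dimethylocta-2,6-dien-1-yl]-3,5-dihydroxy-4-(3-methylbut-2-en-1-yl)-6-[(2R)-5-methyl-2-(prop-1-en-2-yl)hex-4-en-1-yl]cyclohexa-2,4-dien-1-one | CC(C)=CC[C@@H](C(C)=C)C[C@]1(C/C=C(\C)[C@@H](OC(C)=O)CC=C(C)C)C(O)=C(CC=C(C)C)C(O)=C(C(=O)c2ccc(OC(=O)C(C)(C)C)c(OC(=O)C(C)(C)C)c2)C1=O | intermediate
22 | (1S,5S,7R)-3-[3,4-bis(pivaloyloxy)benzoyl]-1-[(2E,4S)-4-acetoxy-3,7-dimethylocta-2,6-dien-1-yl]-2-hydroxy-6,6-dimethyl-5,7-bis(3-methylbut-2-en-1-yl)bicyclo[3.3.1]non-2-ene-4,9-dione | CC(C)=CC[C@@H]1C[C@]2(C/C=C(\C)[C@@H](OC(C)=O)CC=C(C)C)C(=O)[C@@](CC=C(C)C)(C(=O)C(C(=O)c3ccc(OC(=O)C(C)(C)C)c(OC(=O)C(C)(C)C)c3)=C2O)C1(C)C | intermediate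
23 | (1S,5S,7R)-3-(3,4-dihydroxybenzoyl)-2-hydroxy-1-[(2E,4S)-4-hydroxy-3,7-dimethylocta-2,6-dien-1-yl]-6,6-dimethyl-5,7-bis(3-methylbut-2-en-1-yl)bicyclo[3.3.1]non-2-ene-4,9-dione | CC(C)=CC[C@@H]1C[C@]2(C/C=C(\C)[C@@H](O)CC=C(C)C)C(=O)[C@@](CC=C(C)C)(C(=O)C(C(=O)c3ccc(O)c(O)c3)=C2O)C1(C)C | target

**Step count**
Total: 16 steps. Longest linear sequence: 10 steps (4, 5, 6, 7, 8, 12, 13, 14, 15, 16, from 6 and 7).

**Three steps most likely to fail**

Step 15 (cation–enol cyclisation). Formic acid can also protonate the four trisubstituted alkenes, close the enol oxygen instead of carbon, or ionise the secondary allylic acetate. The fallback separates cation generation from Brønsted acid and sets out from 21. A hydrogen-atom-transfer/radical–polar crossover hydroalkoxylation (Co(salen), a divalent cobalt complex, with PhSiH3 and N-fluoro-2,4,6-trimethylpyridinium tetrafluoroborate) reacts only at the 1,1-disubstituted alkene and closes the flanking enol oxygen onto the tertiary carbon. This gives the pyranyl enol ether (3R,4aR)-6-[3,4-bis(pivaloyloxy)benzoyl]-4a-[(2E,4S)-4-acetoxy-3,7-dimethylocta-2,6-dien-1-yl]-7-hydroxy-2,2-dimethyl-3,8-bis(3-methylbut-2-en-1-yl)-3,4-dihydro-2H-chromen-5(4aH)-one F1. BF3·OEt2 in CH2Cl2 at −78 °C then re-ionises only that tertiary C–O bond, and the cation is captured at the prenylated carbon, which comes back to the route at 22.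

Step 12 (dearomative allylation). Risks are O-allylation, low facial control at the new quaternary centre, E/Z erosion in the π-allyl complex and ionisation of the secondary acetate. The fallback replaces the π-allyl electrophile by an SN2 partner under ion-pair control and sets out from 17 and 13. Lipase hydrolysis (Candida antarctica lipase B, pH 7 buffer) of the primary acetate of 17 gives (2E,4S)-1-hydroxy-3,7-dimethylocta-2,6-dien-4-yl acetate F2. CBr4/PPh3 converts it into (2E,4S)-1-bromo-3,7-dimethylocta-2,6-dien-4-yl acetate F3. C-alkylation of 13 with F3 under chiral phase-transfer conditions (CsOH·H2O, N-(9-anthracenylmethyl)cinchonidinium bromide, CH2Cl2, −40 °C) comes back to the route at 18.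

Step 13 (removal of the blocking ester). The chelated methyl ester may resist iodide, or the liberated MeI may methylate the enol. The fallback uses chlorine as the blocking group and sets out from 3. Friedel–Crafts acylation of benzene-1,3,5-triol F4 with 3 gives [3,4-bis(pivaloyloxy)phenyl](2,4,6-trihydroxyphenyl)methanone F5. One equivalent of N-chlorosuccinimide gives (3-chloro-2,4,6-trihydroxyphenyl)[3,4-bis(pivaloyloxy)phenyl]methanone F6. C-alkylation with 12 (LiN(SiMe3)2, THF) gives [3,4-bis(pivaloyloxy)phenyl]{3-chloro-2,4,6-trihydroxy-5-[(2R)-5-methyl-2-(prop-1-en-2-yl)hex-4-en-1-yl]phenyl}methanone F7. Palladium-catalysed allylation with 17 as in step 12, using whichever ligand enantiomer leads to the 6R series, gives (6R)-2-[3,4-bis(pivaloyloxy)benzoyl]-6-[(2E,4S)-4-acetoxy-3,7-dimethylocta-2,6-dien-1-yl]-4-chloro-3,5-dihydroxy-6-[(2R)-5-methyl-2-(prop-1-en-2-yl)hex-4-en-1-yl]cyclohexa-2,4-dien-1-one F8. Zn/AcOH at rt removes the chlorine and comes back to the route at 20.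

**Further compounds**
F1 | step 15 | (3R,4aR)-6-[3,4-bis(pivaloyloxy)benzoyl]-4a-[(2E,4S)-4-acetoxy-3,7-dimethylocta-2,6-dien-1-yl]-7-hydroxy-2,2-dimethyl-3,8-bis(3-methylbut-2-en-1-yl)-3,4-dihydro-2H-chromen-5(4aH)-one | CC(C)=CC[C@@H]1C[C@]2(C/C=C(\C)[C@@H](OC(C)=O)CC=C(C)C)C(OC1(C)C)=C(CC=C(C)C)C(O)=C(C(=O)c3ccc(OC(=O)C(C)(C)C)c(OC(=O)C(C)(C)C)c3)C2=O
F2 | step 12 | (2E,4S)-1-hydroxy-3,7-dimethylocta-2,6-dien-4-yl acetate | OC/C=C(\C)[C@@H](OC(C)=O)CC=C(C)C
F3 | step 12 | (2E,4S)-1-bromo-3,7-dimethylocta-2,6-dien-4-yl acetate | BrC/C=C(\C)[C@@H](OC(C)=O)CC=C(C)C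
F4 | step 13 | benzene-1,3,5-triol (phloroglucinol) | Oc1cc(O)cc(O)c1
F5 | step 13 | [3,4-bis(pivaloyloxy)phenyl](2,4,6-trihydroxyphenyl)methanone | CC(C)(C)C(=O)Oc1ccc(cc1OC(=O)C(C)(C)C)C(=O)c1c(O)cc(O)cc1O
F6 | step 13 | (3-chloro-2,4,6-trihydroxyphenyl)[3,4-bis(pivaloyloxy)phenyl]methanone | CC(C)(C)C(=O)Oc1ccc(cc1OC(=O)C(C)(C)C)C(=O)c1c(O)cc(O)c(Cl)c1O
F7 | step 13 | [3,4-bis(pivaloyloxy)phenyl]{3-chloro-2,4,6-trihydroxy-5-[(2R)-5-methyl-2-(prop-1-en-2-yl)hex-4-en-1-yl]phenyl}methanone | CC(C)=CC[C@@H](C(C)=C)Cc1c(O)c(Cl)c(O)c(C(=O)c2ccc(OC(=O)C(C)(C)C)c(OC(=O)C(C)(C)C)c2)c1O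
F8 | step 13 | (6R)-2-[3,4-bis(pivaloyloxy)benzoyl]-6-[(2E,4S)-4-acetoxy-3,7-dimethylocta-2,6-dien-1-yl]-4-chloro-3,5-dihydroxy-6-[(2R)-5-methyl-2-(prop-1-en-2-yl)hex-4-en-1-yl]cyclohexa-2,4-dien-1-one | CC(C)=CC[C@@H](C(C)=C)C[C@]1(C/C=C(\C)[C@@H](OC(C)=O)CC=C(C)C)C(O)=C(Cl)C(O)=C(C(=O)c2ccc(OC(=O)C(C)(C)C)c(OC(=O)C(C)(C)C)c2)C1=O
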